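**Plan**

Locants: the 16-carbon chain is counted from the hydroxymethyl carbon of the side chain on the ring CH–O carbon (C1) through the ring carbons C6 (CH–O), C7 (C–CH3, lactone oxygen), C8, C9, C10 (CHOH) and C11 (fully substituted) to the hydroxymethyl carbon of the other side chain (C16).
Retrosynthesis: after C10–OH is taken back to the ketone, the bond from C11 to the lactone carbonyl is cut; this opens the 1,4-dioxan-2-one ring and the seven-membered lactone ring together and leaves an oxepan-3-one with an imidazole-1-carboxylate on the C7 oxygen. Behind it, C11–C12 (alkylation), C10–C11 (Dieckmann), O–C11 (O–H insertion), C8–C9 (Claisen) and C6–C7 (Grignard) are cut.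
Enabling feature: C11 sits between the C10 carbonyl and the ring oxygen and is the α-carbon of the lactone, so the core is a masked β-keto lactone; in the oxepane ring C11 lies 1,4 across from C7, whose oxygen can hold the acyl carbon over it.
Forward: nerol → C1–C6 aldehyde → isopropenyl carbinol → Johnson–Claisen (E C6=C7, adds C8–C10) → epoxidation and lactonization (a γ-lactone, opened again later) → O–H insertion and Dieckmann ring expansion (oxepan-3-one) → alkylation with the C12–C16 iodide → C8=C9 enone, loss of the ester, C7 imidazolide → transannular C-acylation (dioxanone and lactone rings) → conjugate reduction, ketone reduction, desilylation.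
Stereochemistry: C6 and C7 from a Shi epoxidation of the E alkene and its invertive opening at C7; C11 from C7 through the tether in the key step; C10 from a CBS reduction; the C2=C3 Z alkene from nerol; the C14=C15 Z alkene from a Wittig reaction of an α-silyloxy ketone.

Key step: step 18

Remark: a saturated oxepan-3-one has a second enolizable carbon, C9, only two ring bonds from C7, and its enolate could close a five-membered lactone onto the same acyl group; the cyclization is therefore run on the C8=C9 enone, where C11 carries the only acidic hydrogen, and the alkene is reduced afterwards.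
Remark: the L-fructose-derived Shi ketone (1,2:4,5-di-O-isopropylidene-β-L-erythro-2,3-hexodiulo-2,6-pyranose) is assumed to be accessible from L-sorbose by the published sequence and is used only as a catalyst.
Abbreviations: TBDPS = tert-butyldiphenylsilyl, TBS = tert-butyldimethylsilyl, TES = triethylsilyl, CDI = 1,1'-carbonyldiimidazole, CSA = camphorsulfonic acid, PPTS = pyridinium p-toluenesulfonate. Oxepane locants in names: O1, C2 = C11, C3 = C10, C4 = C9, C5 = C8, C6 = C7, C7 = C6.

**Route**

Step 1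
Reactants: 1 nerol
Product: 2 neryl TBDPS ether
Conditions: TBDPSCl, imidazole, DMF, 0 °C to rt
Reagents that add atoms: tert-butyl(chloro)diphenylsilane, CC(C)(C)[Si](Cl)(c1ccccc1)c1ccccc1
Why: Silylation of the primary allylic alcohol (silyl ether formation), the TBDPS group being chosen because it must survive periodic acid, a 140 °C Claisen rearrangement, hot LiCl and the later acidic removal of a triethylsilyl ether.

Step 2
Reactants: 2 neryl TBDPS ether
Product: 4 (4Z)-6-(TBDPS-oxy)-4-methylhex-4-enal, via 6,7-epoxide 3 (not isolated)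
Conditions: mCPBA, NaHCO3, CH2Cl2, −20 to 0 °C; then H5IO6, THF/H2O, 0 °C
Reagents that add atoms: 3-chloroperoxybenzoic acid, OOC(=O)c1cccc(Cl)c1
Why: Prilezhaev epoxidation takes the electron-rich distal trisubstituted alkene in preference to the C2=C3 alkene, which is deactivated by its allylic oxygen, and periodic acid then cleaves the epoxide through the diol (Malaprade-type cleavage) to the C6 aldehyde and acetone.

Step 3
Reactants: 4 (4Z)-6-(TBDPS-oxy)-4-methylhex-4-enal; 5 isopropenylmagnesium bromide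
Product: 6 (6Z)-8-(TBDPS-oxy)-2,6-dimethylocta-1,6-dien-3-ol (racemic)
Conditions: THF, −78 to 0 °C; aq NH4Cl
Reagents that add atoms: none
Why: Grignard addition to the aldehyde forms the C6–C7 bond and brings in C7, its methyl group and C8; the carbinol centre is left racemic because it is erased in step 4.

Step 4
Reactants: 6 allylic alcohol; 7 triethyl orthoacetate
Product: 8 ethyl (4E,8Z)-10-(TBDPS-oxy)-4,8-dimethyldeca-4,8-dienoate
Conditions: MeC(OEt)3 (excess), EtCO2H (cat.), 140 °C, EtOH distilled off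
Reagents that add atoms: none
Why: Johnson–Claisen rearrangement of the ketene acetal formed from the secondary allylic alcohol, whose chair transition state with the C5 chain equatorial gives the E C6=C7 alkene and adds C9 and C10 as the ethyl ester.

Step 5
Reactants: 8 dienoate
Product: 10 (5R)-5-[(1S,4Z)-1-hydroxy-4-methyl-6-(TBDPS-oxy)hex-4-en-1-yl]-5-methyloxolan-2-one, via epoxy ester 9 (not isolated)
Conditions: L-fructose-derived Shi ketone (30 mol %), Oxone (2KHSO5·KHSO4·K2SO4), K2CO3, Bu4NHSO4, MeCN/CH2(OMe)2/aq Na2B4O7 buffer, 0 °C; then CSA (10 mol %), wet CH2Cl2, rt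
Reagents that add atoms: potassium peroxymonosulfate (active part of Oxone), [K+].[O-]S(=O)(=O)OO; water, O
Why: Shi epoxidation with the dioxirane of the L-fructose-derived ketone attacks the unhindered E-trisubstituted C6=C7 alkene through the spiro transition state (the C2=C3 alkene is slower because of its allylic silyloxy group) and should give the 6S,7S epoxide, which under acid is opened 5-exo by the ester carbonyl at the tertiary C7 with inversion, so that C6 keeps its oxygen as S and C7 becomes R in the γ-lactone.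

Step 6
Reactants: 10 hydroxy lactone; 11 ethyl diazoacetate
Product: 12 ethyl glycolate ether of 10 at the C6 oxygen
Conditions: Rh2(OAc)4 (2 mol %), 11 added slowly, CH2Cl2, rt
Reagents that add atoms: none
Why: Rhodium-carbenoid O–H insertion etherifies the hindered C6 hydroxyl under neutral conditions, which avoids translactonization, and is much faster than cyclopropanation of a trisubstituted alkene; the carbenoid carbon becomes C11.

Step 7
Reactants: 12 glycolate ether
Product: 15 ethyl 3-oxo-6-(TES-oxy)oxepane-2-carboxylate bearing the C1–C5 arm (both C11 epimers), via dilithium salt 13 (not isolated), via bis-silyl enol ether 14 (not isolated)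
Conditions: LiN(SiMe3)2 (2.2 equiv), THF, −78 to 0 °C; Et3SiOTf (2.4 equiv), −78 °C; 1 M aq citric acid
Reagents that add atoms: triethylsilyl trifluoromethanesulfonate, CC[Si](CC)(CC)OS(=O)(=O)C(F)(F)F
Why: Dieckmann-type Claisen condensation in which the glycolate enolate (C11) adds to the lactone carbonyl (C10) through a six-membered transition ring that runs over the lactone oxygen, after which the tetrahedral intermediate opens to the oxepan-3-one, the stabilized β-keto ester enolate drives the ring expansion and the tertiary C7 alkoxide that is released is silylated in the same flask (the enol silyl ether falls off on acidic work-up).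

Step 8
Reactants: 16 (3-bromopropoxy)(tert-butyl)dimethylsilane; 17 triphenylphosphine
Product: 18 [3-(TBS-oxy)propyl]triphenylphosphonium bromide
Conditions: MeCN, reflux
Reagents that add atoms: none
Why: SN2 quaternization of triphenylphosphine by the primary bromide gives the phosphonium salt.

Step 9
Reactants: 19 hydroxyacetone
Product: 20 1-(TBDPS-oxy)propan-2-one
Conditions: TBDPSCl, imidazole, CH2Cl2, 0 °C to rt
Reagents that add atoms: tert-butyl(chloro)diphenylsilane, CC(C)(C)[Si](Cl)(c1ccccc1)c1ccccc1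
Why: Silylation of the primary alcohol of hydroxyacetone gives the α-silyloxy ketone needed for the Wittig step.

Step 10
Reactants: 18 phosphonium salt; 20 1-(TBDPS-oxy)propan-2-one
Product: 22 (2Z)-1-(TBDPS-oxy)-5-(TBS-oxy)-2-methylpent-2-ene, via phosphorus ylide 21 (not isolated)
Conditions: NaN(SiMe3)2, THF, −78 °C; then 20, −78 °C to rt
Reagents that add atoms: none
Why: Wittig olefination of an α-silyloxy methyl ketone with a non-stabilized ylide under lithium-free conditions, a combination known to put the CH2O group cis to the ylide chain, which makes the C14=C15 alkene Z.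

Step 11
Reactants: 22 bis-silyl ether
Product: 23 (3Z)-5-(TBDPS-oxy)-4-methylpent-3-en-1-ol
Conditions: PPTS (cat.), EtOH, 40 °C
Reagents that add atoms: none
Why: Acid-catalysed solvolysis removes the primary TBS ether, while the TBDPS ether is far more stable to acid and stays.

Step 12
Reactants: 23 homoallylic alcohol
Product: 24 (2Z)-1-(TBDPS-oxy)-5-iodo-2-methylpent-2-ene
Conditions: I2, PPh3, imidazole, CH2Cl2, 0 °C
Reagents that add atoms: iodine, II
Why: Appel-type iodination, SN2 displacement of the oxyphosphonium by iodide at the primary carbon.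

Step 13
Reactants: 15 β-keto ester; 24 iodide
Product: 25 C11-alkylated β-keto ester (both C11 epimers)
Conditions: NaH, DMF, 0 °C; then 24, 40 °C
Reagents that add atoms: none
Why: C-alkylation of the cyclic β-keto ester enolate by the primary homoallylic iodide forms the C11–C12 bond; the configuration of the new quaternary centre is of no concern because the ester leaves in step 15 and C11 is set in step 18.

Step 14
Reactants: 25 alkylated β-keto ester
Product: 27 C8=C9 enone β-keto ester (both C11 epimers), via trimethylsilyl enol ether 26 (not isolated)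
Conditions: LiN(iPr)2, Me3SiCl, THF, −78 °C; then Pd(OAc)2, MeCN, rt
Reagents that add atoms: none
Why: Saegusa–Ito dehydrogenation through the silyl enol ether; because C11 is quaternary at this stage, C9 is the only enolizable carbon, so the C8=C9 enone forms without a regiochemical choice, and this takes away the C9 protons before the key step.

Step 15
Reactants: 27 enone β-keto ester
Product: 28 6-(TES-oxy)-6,7-dihydrooxepin-3(2H)-one bearing both arms (both C11 epimers)
Conditions: LiCl, H2O, DMSO, 150 °C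
Reagents that add atoms: none
Why: Krapcho dealkoxycarbonylation of the quaternary β-keto ester gives C11–H as a mixture of epimers, both of which are used in step 18.

Step 16
Reactants: 28 silyloxy enone
Product: 29 tertiary alcohol (C7–OH) of the enone
Conditions: CSA (0.2 equiv), MeOH/CH2Cl2, 0 °C to rt
Reagents that add atoms: none
Why: Acid-catalysed methanolysis cleaves the triethylsilyl ether, which is several orders of magnitude more labile to acid than the two primary TBDPS ethers.

Step 17
Reactants: 29 hydroxy enone; 30 CDI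
Product: 31 C7 imidazole-1-carboxylate of the enone (both C11 epimers)
Conditions: NaN(SiMe3)2 (1.05 equiv), THF, −78 °C; 30 (2.5 equiv), −78 to −30 °C; AcOH quench
Reagents that add atoms: none
Why: Acylation of the tertiary sodium alkoxide by CDI gives the imidazole-1-carboxylate (the O–H is the first proton to go); the low temperature and the cold acidic quench keep the imidazolide that is set free from deprotonating C11.

Step 18
Reactants: 31 C7 imidazole-1-carboxylate
Product: 32 (1R,5R,9S)-6,8-dioxabicyclo[3.2.2]non-3-ene-2,7-dione bearing both arms and the C5 methyl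
Conditions: NaH (1.3 equiv), THF, 0 °C to rt; aq NH4Cl
Reagents that add atoms: none
Why: NaH, helped by the imidazolide it liberates, removes the C11 proton, the only acidic one in 31 because C9 is vinylic and C7 is quaternary, and the cross-conjugated enolate adds through carbon to the carbonyl of the imidazole carboxylate held on the C7 oxygen 1,4 across the ring; loss of imidazolide completes the C-acylation. The closest known reaction type is the intramolecular Claisen (Dieckmann-type) acylation of a ketone enolate by a carbonate-like acyl donor, the aliphatic counterpart of the Baker–Venkataraman oxygen-to-carbon acyl transfer. The one new bond from C11 to the carbonyl carbon closes the 1,4-dioxan-2-one ring in a 6-(enolexo)-exo-trig mode and, counted through C8–C10, the seven-membered lactone ring in a 7-(enolendo)-exo-trig mode. C11 becomes R because the acyl carbon is tied to the C7 oxygen and can reach only the enolate face on which that oxygen lies, so both C11 epimers of 31 give the same product. The step needs C- rather than O-acylation and C11 rather than C9: O-acylation would give a strained bridgehead enol carbonate that imidazolide can reopen, whereas the C-acylated product has no acidic proton left, and the C8=C9 double bond removes the C9 protons that in a saturated ring would let a five-membered lactone close instead.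

Step 19
Reactants: 32 bicyclic enone
Product: 33 (1R,5R,9S)-6,8-dioxabicyclo[3.2.2]nonane-2,7-dione bearing both arms
Conditions: [(Ph3P)CuH]6 (0.4 equiv), H2O (3 equiv), benzene, rt
Reagents that add atoms: none
Why: Conjugate reduction with Stryker's reagent (copper hydride 1,4-addition, protonation of the copper enolate by water) saturates only the C8=C9 enone alkene and leaves the isolated trisubstituted alkenes, the ketone and the lactone untouched.

Step 20
Reactants: 33 keto lactone
Product: 34 (1R,2S,5R,9S)-2-hydroxy lactone with both TBDPS ethers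
Conditions: (R)-2-methyl-CBS-oxazaborolidine (0.5 equiv), catecholborane (2 equiv), toluene, −78 to −40 °C; then MeOH, aq NaHCO3
Reagents that add atoms: none
Why: Corey–Bakshi–Shibata reduction, in which the (R)-oxazaborolidine binds the ketone oxygen on the side of the C9 methylene, away from the quaternary C11, and delivers hydride to the C10 face that looks toward the ring ether oxygen, which should set C10 as S with the hydroxyl syn to the lactone bridge; reagent control is chosen because both faces of the bicyclic ketone are flanked by heteroatom bridges and a dependable substrate bias is not expected.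

Step 21
Reactants: 34 bis-TBDPS ether
Product: 35 target, (1R,2S,5R,9S)-2-hydroxy-1-[(3Z)-5-hydroxy-4-methylpent-3-en-1-yl]-9-[(3Z)-5-hydroxy-3-methylpent-3-en-1-yl]-5-methyl-6,8-dioxabicyclo[3.2.2]nonan-7-one
Conditions: HF·pyridine (excess), pyridine, THF, 0 °C to rt
Reagents that add atoms: none
Why: Fluoride cleavage of both primary TBDPS ethers (Si–O to Si–F exchange) in a slightly acidic medium, which avoids the retro-aldol opening that a basic fluoride source could start at the β-hydroxy lactone.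

**Compound list**

1 | nerol, (2Z)-3,7-dimethylocta-2,6-dien-1-ol | CC(C)=CCC/C(C)=C\CO | starting material
2 | tert-butyl{[(2Z)-3,7-dimethylocta-2,6-dien-1-yl]oxy}diphenylsilane | CC(C)=CCC/C(C)=C\CO[Si](c1ccccc1)(c1ccccc1)C(C)(C)C | intermediate
3 | tert-butyl{[(2Z)-5-(3,3-dimethyloxiran-2-yl)-3-methylpent-2-en-1-yl]oxy}diphenylsilane (racemic) | CC1(C)OC1CC/C(C)=C\CO[Si](c1ccccc1)(c1ccccc1)C(C)(C)C | intermediate
4 | (4Z)-6-(TBDPS-oxy)-4-methylhex-4-enal | O=CCC/C(C)=C\CO[Si](c1ccccc1)(c1ccccc1)C(C)(C)C | intermediate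
5 | isopropenylmagnesium bromide | CC(=C)[Mg]Br | starting material
6 | (6Z)-8-(TBDPS-oxy)-2,6-dimethylocta-1,6-dien-3-ol (racemic) | C=C(C)C(O)CC/C(C)=C\CO[Si](c1ccccc1)(c1ccccc1)C(C)(C)C | intermediate
7 | triethyl orthoacetate | CC(OCC)(OCC)OCC | starting material
8 | ethyl (4E,8Z)-10-(TBDPS-oxy)-4,8-dimethyldeca-4,8-dienoate | CCOC(=O)CC/C(C)=C/CC/C(C)=C\CO[Si](c1ccccc1)(c1ccccc1)C(C)(C)C | intermediate
9 | ethyl 3-{(2S,3S)-2-methyl-3-[(3Z)-3-methyl-5-(TBDPS-oxy)pent-3-en-1-yl]oxiran-2-yl}propanoate | CCOC(=O)CC[C@]1(C)O[C@H]1CC/C(C)=C\CO[Si](c1ccccc1)(c1ccccc1)C(C)(C)C | intermediate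
10 | (5R)-5-[(1S,4Z)-1-hydroxy-4-methyl-6-(TBDPS-oxy)hex-4-en-1-yl]-5-methyloxolan-2-one | O=C1CC[C@@](C)(O1)[C@@H](O)CC/C(C)=C\CO[Si](c1ccccc1)(c1ccccc1)C(C)(C)C | intermediate
11 | ethyl diazoacetate | CCOC(=O)C=[N+]=[N-] | starting material
12 | ethyl 2-{[(1S,4Z)-4-methyl-1-[(2R)-2-methyl-5-oxooxolan-2-yl]-6-(TBDPS-oxy)hex-4-en-1-yl]oxy}acetate | O=C1CC[C@@](C)(O1)[C@@H](OCC(=O)OCC)CC/C(C)=C\CO[Si](c1ccccc1)(c1ccccc1)C(C)(C)C | intermediate
13 | dilithium alkoxide enolate of ethyl (6R,7S)-6-hydroxy-6-methyl-7-[(3Z)-3-methyl-5-(TBDPS-oxy)pent-3-en-1-yl]-3-oxooxepane-2-carboxylate | [Li+].[Li+].CCOC(=O)C1=C([O-])CC[C@@](C)([O-])[C@H](CC/C(C)=C\CO[Si](c2ccccc2)(c2ccccc2)C(C)(C)C)O1 | intermediate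
14 | ethyl (6R,7S)-6-methyl-7-[(3Z)-3-methyl-5-(TBDPS-oxy)pent-3-en-1-yl]-3,6-bis(TES-oxy)-4,5,6,7-tetrahydrooxepine-2-carboxylate | CCOC(=O)C1=C(O[Si](CC)(CC)CC)CC[C@@](C)(O[Si](CC)(CC)CC)[C@H](CC/C(C)=C\CO[Si](c2ccccc2)(c2ccccc2)C(C)(C)C)O1 | intermediate
15 | ethyl (6R,7S)-6-methyl-7-[(3Z)-3-methyl-5-(TBDPS-oxy)pent-3-en-1-yl]-3-oxo-6-(TES-oxy)oxepane-2-carboxylate (both C2 epimers) | CCOC(=O)C1O[C@@H](CC/C(C)=C\CO[Si](c2ccccc2)(c2ccccc2)C(C)(C)C)[C@](C)(O[Si](CC)(CC)CC)CCC1=O | intermediate
16 | (3-bromopropoxy)(tert-butyl)dimethylsilane | BrCCCO[Si](C)(C)C(C)(C)C | starting material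
17 | triphenylphosphine | c1ccc(cc1)P(c1ccccc1)c1ccccc1 | starting material
18 | [3-(TBS-oxy)propyl]triphenylphosphonium bromide | [Br-].CC(C)(C)[Si](C)(C)OCCC[P+](c1ccccc1)(c1ccccc1)c1ccccc1 | intermediate
19 | hydroxyacetone, 1-hydroxypropan-2-one | CC(=O)CO | starting material
20 | 1-(TBDPS-oxy)propan-2-one | CC(=O)CO[Si](c1ccccc1)(c1ccccc1)C(C)(C)C | intermediate
21 | [3-(TBS-oxy)propylidene]triphenylphosphorane | CC(C)(C)[Si](C)(C)OCCC=P(c1ccccc1)(c1ccccc1)c1ccccc1 | intermediate
22 | (2Z)-1-(TBDPS-oxy)-5-(TBS-oxy)-2-methylpent-2-ene | CC(C)(C)[Si](C)(C)OCC/C=C(C)\CO[Si](c1ccccc1)(c1ccccc1)C(C)(C)C | intermediate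
23 | (3Z)-5-(TBDPS-oxy)-4-methylpent-3-en-1-ol | OCC/C=C(C)\CO[Si](c1ccccc1)(c1ccccc1)C(C)(C)C | intermediate
24 | (2Z)-1-(TBDPS-oxy)-5-iodo-2-methylpent-2-ene | ICC/C=C(C)\CO[Si](c1ccccc1)(c1ccccc1)C(C)(C)C | intermediate
25 | ethyl (6R,7S)-6-methyl-2-[(3Z)-4-methyl-5-(TBDPS-oxy)pent-3-en-1-yl]-7-[(3Z)-3-methyl-5-(TBDPS-oxy)pent-3-en-1-yl]-3-oxo-6-(TES-oxy)oxepane-2-carboxylate (both C2 epimers) | CCOC(=O)C1(CC/C=C(C)\CO[Si](c2ccccc2)(c2ccccc2)C(C)(C)C)O[C@@H](CC/C(C)=C\CO[Si](c2ccccc2)(c2ccccc2)C(C)(C)C)[C@](C)(O[Si](CC)(CC)CC)CCC1=O | intermediate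
26 | ethyl (6R,7S)-6-methyl-2-[(3Z)-4-methyl-5-(TBDPS-oxy)pent-3-en-1-yl]-7-[(3Z)-3-methyl-5-(TBDPS-oxy)pent-3-en-1-yl]-6-(TES-oxy)-3-(trimethylsilyloxy)-2,5,6,7-tetrahydrooxepine-2-carboxylate | CCOC(=O)C1(CC/C=C(C)\CO[Si](c2ccccc2)(c2ccccc2)C(C)(C)C)O[C@@H](CC/C(C)=C\CO[Si](c2ccccc2)(c2ccccc2)C(C)(C)C)[C@](C)(O[Si](CC)(CC)CC)CC=C1O[Si](C)(C)C | intermediate
27 | ethyl (6R,7S)-6-methyl-2-[(3Z)-4-methyl-5-(TBDPS-oxy)pent-3-en-1-yl]-7-[(3Z)-3-methyl-5-(TBDPS-oxy)pent-3-en-1-yl]-3-oxo-6-(TES-oxy)-2,3,6,7-tetrahydrooxepine-2-carboxylate (both C2 epimers) | CCOC(=O)C1(CC/C=C(C)\CO[Si](c2ccccc2)(c2ccccc2)C(C)(C)C)O[C@@H](CC/C(C)=C\CO[Si](c2ccccc2)(c2ccccc2)C(C)(C)C)[C@](C)(O[Si](CC)(CC)CC)C=CC1=O | intermediate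
28 | (6R,7S)-6-methyl-2-[(3Z)-4-methyl-5-(TBDPS-oxy)pent-3-en-1-yl]-7-[(3Z)-3-methyl-5-(TBDPS-oxy)pent-3-en-1-yl]-6-(TES-oxy)-6,7-dihydrooxepin-3(2H)-one (both C2 epimers) | C1(CC/C=C(C)\CO[Si](c2ccccc2)(c2ccccc2)C(C)(C)C)O[C@@H](CC/C(C)=C\CO[Si](c2ccccc2)(c2ccccc2)C(C)(C)C)[C@](C)(O[Si](CC)(CC)CC)C=CC1=O | intermediate
29 | (6R,7S)-6-hydroxy-6-methyl-2-[(3Z)-4-methyl-5-(TBDPS-oxy)pent-3-en-1-yl]-7-[(3Z)-3-methyl-5-(TBDPS-oxy)pent-3-en-1-yl]-6,7-dihydrooxepin-3(2H)-one (both C2 epimers) | C1(CC/C=C(C)\CO[Si](c2ccccc2)(c2ccccc2)C(C)(C)C)O[C@@H](CC/C(C)=C\CO[Si](c2ccccc2)(c2ccccc2)C(C)(C)C)[C@](C)(O)C=CC1=O | intermediate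
30 | 1,1'-carbonyldiimidazole | O=C(n1ccnc1)n1ccnc1 | starting material
31 | (6R,7S)-6-methyl-2-[(3Z)-4-methyl-5-(TBDPS-oxy)pent-3-en-1-yl]-7-[(3Z)-3-methyl-5-(TBDPS-oxy)pent-3-en-1-yl]-3-oxo-2,3,6,7-tetrahydrooxepin-6-yl 1H-imidazole-1-carboxylate (both C2 epimers) | C1(CC/C=C(C)\CO[Si](c2ccccc2)(c2ccccc2)C(C)(C)C)O[C@@H](CC/C(C)=C\CO[Si](c2ccccc2)(c2ccccc2)C(C)(C)C)[C@](C)(OC(=O)n2ccnc2)C=CC1=O | intermediate
32 | (1R,5R,9S)-5-methyl-1-[(3Z)-4-methyl-5-(TBDPS-oxy)pent-3-en-1-yl]-9-[(3Z)-3-methyl-5-(TBDPS-oxy)pent-3-en-1-yl]-6,8-dioxabicyclo[3.2.2]non-3-ene-2,7-dione | C/C(=C/CC[C@@]12O[C@@H](CC/C(C)=C\CO[Si](c3ccccc3)(c3ccccc3)C(C)(C)C)[C@@](C)(C=CC1=O)OC2=O)CO[Si](c1ccccc1)(c1ccccc1)C(C)(C)C | intermediate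
33 | (1R,5R,9S)-5-methyl-1-[(3Z)-4-methyl-5-(TBDPS-oxy)pent-3-en-1-yl]-9-[(3Z)-3-methyl-5-(TBDPS-oxy)pent-3-en-1-yl]-6,8-dioxabicyclo[3.2.2]nonane-2,7-dione | C/C(=C/CC[C@@]12O[C@@H](CC/C(C)=C\CO[Si](c3ccccc3)(c3ccccc3)C(C)(C)C)[C@@](C)(CCC1=O)OC2=O)CO[Si](c1ccccc1)(c1ccccc1)C(C)(C)C | intermediate
34 | (1R,2S,5R,9S)-2-hydroxy-5-methyl-1-[(3Z)-4-methyl-5-(TBDPS-oxy)pent-3-en-1-yl]-9-[(3Z)-3-methyl-5-(TBDPS-oxy)pent-3-en-1-yl]-6,8-dioxabicyclo[3.2.2]nonan-7-one | C/C(=C/CC[C@@]12O[C@@H](CC/C(C)=C\CO[Si](c3ccccc3)(c3ccccc3)C(C)(C)C)[C@@](C)(CC[C@@H]1O)OC2=O)CO[Si](c1ccccc1)(c1ccccc1)C(C)(C)C | intermediate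
35 | (1R,2S,5R,9S)-2-hydroxy-1-[(3Z)-5-hydroxy-4-methylpent-3-en-1-yl]-9-[(3Z)-5-hydroxy-3-methylpent-3-en-1-yl]-5-methyl-6,8-dioxabicyclo[3.2.2]nonan-7-one (CNP0105745.1) | C/C(=C/CC[C@@]12O[C@@H](CC/C(C)=C\CO)[C@@](C)(CC[C@@H]1O)OC2=O)CO | target

**Count and risks**

Total steps: 21 (16 in the main line, 5 for the iodide 24).
Longest linear sequence: 16 steps (nerol to 35: steps 1–7 and 13–21).

Steps most likely to fail:

1. Step 18. The enolate may be acylated at oxygen, or pass the acyl group to another molecule, instead of closing the strained bridged C–C bond. The fallback closes the lactone as a C–O bond instead. It sets out from 27: CSA in MeOH cleaves the triethylsilyl ether to the hydroxy keto ester F1, and DBU in toluene at 80 °C with removal of ethanol lets the C7 hydroxyl transesterify onto the C11 ethyl ester. This closes the same two rings and comes back to the route at 32. Only the C11 epimer of F1 with the ester cis to the C7 oxygen can close, so this path depends on the facial selectivity of step 13.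

2. Step 20. Facial selectivity may be poor if the bias of the ketone itself (hydride entering past the lactone bridge, anti to the C11–O bond) works against the catalyst. The fallback replaces facial control by inversion at C10. It sets out from 33: LiBH(s-Bu)3 in THF at −78 °C is used to make the 10R alcohol F2 under substrate control, Tf2O and pyridine give the triflate F3, and Bu4NNO2 in DMF displaces it with inversion (Lattrell–Dax) to the nitrite ester F4, which is hydrolysed on work-up and comes back to the route at 34.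

3. Step 17. Acylation of the hindered tertiary alkoxide may be incomplete, or a proton may move from C11 to the alkoxide so that CDI acylates the enolate between molecules. The fallback puts the acyl donor on without a strong base. It sets out from 29: 4-nitrophenyl chloroformate with pyridine and DMAP in CH2Cl2 gives the 4-nitrophenyl carbonate F5, and NaH in THF then closes it by the same C-acylation with loss of 4-nitrophenoxide, which comes back to the route at 32.

Further compounds
F1 | step 18 | ethyl (6R,7S)-6-hydroxy-6-methyl-2-[(3Z)-4-methyl-5-(TBDPS-oxy)pent-3-en-1-yl]-7-[(3Z)-3-methyl-5-(TBDPS-oxy)pent-3-en-1-yl]-3-oxo-2,3,6,7-tetrahydrooxepine-2-carboxylate (both C2 epimers) | CCOC(=O)C1(CC/C=C(C)\CO[Si](c2ccccc2)(c2ccccc2)C(C)(C)C)O[C@@H](CC/C(C)=C\CO[Si](c2ccccc2)(c2ccccc2)C(C)(C)C)[C@](C)(O)C=CC1=O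
F2 | step 20 | (1R,2R,5R,9S)-2-hydroxy-5-methyl-1-[(3Z)-4-methyl-5-(TBDPS-oxy)pent-3-en-1-yl]-9-[(3Z)-3-methyl-5-(TBDPS-oxy)pent-3-en-1-yl]-6,8-dioxabicyclo[3.2.2]nonan-7-one | C/C(=C/CC[C@@]12O[C@@H](CC/C(C)=C\CO[Si](c3ccccc3)(c3ccccc3)C(C)(C)C)[C@@](C)(CC[C@H]1O)OC2=O)CO[Si](c1ccccc1)(c1ccccc1)C(C)(C)C
F3 | step 20 | trifluoromethanesulfonate of F2 at the C2 (chain C10) oxygen, 2R | C/C(=C/CC[C@@]12O[C@@H](CC/C(C)=C\CO[Si](c3ccccc3)(c3ccccc3)C(C)(C)C)[C@@](C)(CC[C@H]1OS(=O)(=O)C(F)(F)F)OC2=O)CO[Si](c1ccccc1)(c1ccccc1)C(C)(C)C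
F4 | step 20 | nitrite ester of 34 at the C2 (chain C10) oxygen, 2S | C/C(=C/CC[C@@]12O[C@@H](CC/C(C)=C\CO[Si](c3ccccc3)(c3ccccc3)C(C)(C)C)[C@@](C)(CC[C@@H]1ON=O)OC2=O)CO[Si](c1ccccc1)(c1ccccc1)C(C)(C)C
F5 | step 17 | (6R,7S)-6-methyl-2-[(3Z)-4-methyl-5-(TBDPS-oxy)pent-3-en-1-yl]-7-[(3Z)-3-methyl-5-(TBDPS-oxy)pent-3-en-1-yl]-3-oxo-2,3,6,7-tetrahydrooxepin-6-yl 4-nitrophenyl carbonate (both C2 epimers) | C1(CC/C=C(C)\CO[Si](c2ccccc2)(c2ccccc2)C(C)(C)C)O[C@@H](CC/C(C)=C\CO[Si](c2ccccc2)(c2ccccc2)C(C)(C)C)[C@](C)(OC(=O)Oc2ccc(cc2)[N+](=O)[O-])C=CC1=O
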